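## The problem

The target is a diterpenoid ester built on a nine-membered carbocycle. It is numbered here C1 (methylidene-bearing) through C2, the cis C3=C4 alkene and the C5 carbinol to the ring-fusion carbons C8 and C9. The carbocycle is trans-fused to an oxolane (C8, C9, C10, O, C11) whose quaternary ether carbon C11 carries the stearoyloxymethyl group (C12) and an (E)-4-methylpenta-1,3-dienyl chain (C13 onward).

Closing a cyclononene end to end works against transannular strain and gives no control over the cis alkene, so the ring is the central difficulty. Of the four stereocentres, C8 can direct C9 (trans, and correctable by epimerisation while C1 is a carbonyl). C8 cannot reliably direct C11, whose two arms are both CH2–O groups, so C11 needs its own source of asymmetry. The remote tertiary carbinol C5 must be set by the ring conformation or by a reagent.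

The finished molecule is fragile. The skipped C1(=CH2)/C3=C4 diene moves into conjugation with base, the tertiary allylic alcohol ionises with acid, the conjugated diene tolerates neither ultraviolet light nor Lewis acids, and the stearate does not survive enolates or alkoxides.

Two features make the plan possible. First, C1 and C5 are both carbons that can be ketones, separated by C2 and the C3=C4 alkene. Removing C3 and C4 as acetylene leaves C1–C2–C5 as a cycloheptane-1,3-dione, the substrate of a de Mayo two-carbon ring expansion, so the nine-membered ring is never closed end to end. Second, C8 with its C7–C6–C5–C2 arm, C9 and C1 map atom for atom onto ring-opened (S)-limonene, whose isopropenyl carbon becomes C11.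

## Retrosynthesis

**C13=C14 (28 to 23 and 27).** The diene is cut at C13=C14 to aldehyde 23 and prenyl tetrazolyl sulfone 27. The diene would not survive irradiation, a Lewis acidic methylenation or an organocerium addition, so this must be the last carbon–carbon bond. Cutting C15=C16 instead would leave an enal on the core, which is more easily isomerised than the non-enolisable neopentyl aldehyde. The forward reaction must be E-selective and leave the stearate and the free tertiary alcohol untouched.

**Oxygen-level changes (23 to 22, 21 and 19).** Behind 23 lie oxidation of the C13 alcohol 22, desilylation of 21 and acylation of diol 19 at C12. The stearate goes on before C13 is unmasked, so the two C11 arms never have to be told apart late: one is a free hydroxyl and the other a silyl ether from step 3 onward. The forward acylation must pick the primary hydroxyl over the tertiary one.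

**C5–CH3 and C1=CH2 (19 to 18 to 17).** Both one-carbon appendages are cut back to carbonyl groups, giving enone 18 and then dione 17. The ring expansion needs both carbons as carbonyls, so neither group can be installed earlier. Dione 17 has one stereocentre fewer and no exocyclic alkene. Forward, the methylenation must choose the isolated C1 ketone over the C5 enone without base, and the methyl nucleophile must add 1,2 to C5 from the face that gives 5S.

**C2–C3 and C4–C5, with C2–C5 reconnected (17 to 14 and 15).** Removing C3 and C4 as acetylene 15 and rejoining C2 to C5 gives the enol acetate 14 of an oxolane-fused cycloheptane-1,3-dione. Against ring-closing metathesis at C3=C4 or an aldol closure, this cut replaces a medium-ring closure by the opening of a strained bicycle and delivers the cis alkene automatically. The forward step asks for efficient photocycloaddition of a seven-membered enone with a gaseous alkyne, the enol fixed on C5, and gentle cleavage of the acetate.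

**C1–C2 (14 to 13 to 12).** The dione 13 is cut between C1 and C2 to methyl ketone ester 12 (Claisen retron). Cutting C5–C6 would need a less accessible nucleophile. In 12 the usual five-membered alternative is blocked by the trans ring fusion. Forward, a kinetic methyl enolate must be formed in the presence of an ester α-hydrogen.

**O–C11 and C9–C10 (12 to 10 to 8).** The oxolane is opened at its ether bond to C11 and C10 is removed as formaldehyde, leaving the acyclic keto aldehyde epoxide 8. A conjugate addition to a preformed unsaturated oxolane was rejected, because it would leave C8 to be set by the two nearly identical CH2–O arms on C11. Here C8 and C11 come from independent sources and C9 is thermodynamically controlled. Forward, an aldehyde α-hydroxymethylation is needed in the presence of a ketone, followed by a 5-exo epoxide opening with inversion.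

**C1=C5 reconnection and the epoxide (8 to 6, 5, 4 and 1).** Rejoining the aldehyde and ketone carbons of 8 as an alkene gives cyclohexene 6 (ozonolysis retron). Its epoxide comes from allylic alcohol 4 by asymmetric epoxidation (via 5), and 4 is limonene 1 hydroxylated on the isopropenyl methyl group. The chiral pool thus supplies C8 and ten of the skeletal carbons.

**Sulfone (27 to 26 to 24 and 25).** The sulfone comes from prenyl bromide 24 and 1-phenyltetrazole-5-thiol 25 by S-alkylation and oxidation.

## Roads not taken

**Alternative 1:** The cut is C9–C10. In the forward sense a Lewis acid ionises an O-acetoxymethyl group on the C11 oxygen and a tethered allylsilane attacks the oxocarbenium ion through C9, closing the oxolane and creating the C1 methylidene in one step to give A1.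
- Merits: the exocyclic alkene needs no ketone methylenation, and C5 is set early in an acyclic fragment by reliable asymmetric chemistry. On C5 this route is better than the chosen plan.
- Weak points: the nine-membered ring must still be closed from A1, by metathesis between C3 and C4, next to a quaternary centre and in competition with the 1,1-disubstituted alkene. C11 must already be quaternary and configured before the key step, and the alkyne on C11 needs several steps to become the diene.
- Comparison: the chosen plan sets C5 late and by substrate control, but it avoids any medium-ring closure and fixes C11 by a reagent-controlled epoxidation.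

**Alternative 2:** The cut is C8–C9, made forward by Ireland–Claisen rearrangement of the silyl ketene acetal of a thirteen-membered allylic lactone, which contracts to the carbocycle A2.
- Merits: like the chosen plan it avoids end-to-end closure of the nine-membered ring. It also sets C8 and C9 together in a pericyclic step and carries C5 in place from the start.
- Weak points: the C8/C9 outcome depends on enolate geometry and on a chair-versus-boat choice inside a macrocycle, which is hard to predict. The macrolactone with its cis alkene, silyl ether and exocyclic methylene is a long synthesis in itself. After contraction the oxolane must still be built on A2, with C11 created on a 1,1-disubstituted alkene without internal control.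
- Comparison: the chosen plan is shorter and has C11 secured before the ring is expanded. It concedes the early, secure C5.

**Alternative 3:** The cut is O–C11. Forward, Pd2(dba)3 with a chiral diphosphine ionises a bis-allylic carbonate and the C10 hydroxyl attacks the C11 terminus of the [Pd(η3-pentadienyl)(diphosphine)]+ intermediate, giving A3 with the oxolane, C11 and the (E)-diene formed together.
- Merits: it is the most convergent endgame and sets C11 under catalyst control. In step count after the carbocycle is complete it beats the chosen plan.
- Weak points: the hydroxyl must attack the most hindered of three electrophilic positions (C11 rather than C13 or C15) to form a tertiary ether. The step also does nothing for the real problem, the nine-membered ring with C5, C8 and C9, which must be solved beforehand.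
- Comparison: the chosen plan has no regiochemical question at C11 and solves the ring by expansion. Its endgame is longer (six steps from the methyl carbinol).

Key step: step 9

Remarks on the chemistry:
- Atom labels C1–C13 in the names are those defined above.
- Commercial (S)-(−)-limonene is assumed to contain a little of its antipode; that material becomes a diastereomer in step 2 and is removed by chromatography there or at 10.
- Photoadduct 16 forms as the two cis-fused facial isomers; both give 17.

## Steps

Step 1
Reactants: 1 (S)-(−)-limonene
Product: 4 2-[(1S)-4-methylcyclohex-3-en-1-yl]prop-2-en-1-ol, via allyllithium 2 (not isolated), via allylboronate 3 (not isolated)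
Conditions: n-BuLi, TMEDA, hexane, rt; B(OMe)3, THF, −78 °C; H2O2, NaOH, 0 °C
Reagents that add atoms: hydrogen peroxide, OO
Why: Allylic metalation and oxidation: the n-BuLi/TMEDA complex deprotonates the isopropenyl methyl group of limonene to a 2-substituted allyllithium whose two termini are equivalent, so borylation and oxidative work-up can give only one allylic alcohol. The C8 stereocentre is not involved.

Step 2
Reactants: 4 2-[(1S)-4-methylcyclohex-3-en-1-yl]prop-2-en-1-ol
Product: 5 [(2R)-2-[(1S)-4-methylcyclohex-3-en-1-yl]oxiran-2-yl]methanol
Conditions: Ti(OiPr)4 (10 mol%), D-(−)-diisopropyl tartrate (12 mol%), tBuOOH, 4 Å MS, CH2Cl2, −20 °C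
Reagents that add atoms: tert-butyl hydroperoxide, CC(C)(C)OO
Why: Sharpless asymmetric epoxidation: the Ti(OiPr)4–tartrate catalyst epoxidises only the alkene of the allylic alcohol, leaving the ring alkene, and sets C11 under reagent control. The D-(−)-tartrate is chosen because the L-(+)-ester gives (S)-configured 2-substituted glycidols and the (R)-epoxide is needed here.

Step 3
Reactants: 5 [(2R)-2-[(1S)-4-methylcyclohex-3-en-1-yl]oxiran-2-yl]methanol
Product: 6 tert-butyl{[(2S)-2-[(1S)-4-methylcyclohex-3-en-1-yl]oxiran-2-yl]methoxy}diphenylsilane
Conditions: TBDPSCl, imidazole, CH2Cl2, 0 °C → rt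
Reagents that add atoms: tert-butyl(chloro)diphenylsilane, CC(C)(C)[Si](Cl)(c1ccccc1)c1ccccc1
Why: Silylation under imidazole buffering avoids the alkoxide that would scramble C11 by Payne rearrangement. The TBDPS group marks this arm as C13 and is bulky enough not to migrate to the neighbouring C12 oxygen later.

Step 4
Reactants: 6 tert-butyl{[(2S)-2-[(1S)-4-methylcyclohex-3-en-1-yl]oxiran-2-yl]methoxy}diphenylsilane
Product: 8 (3S)-3-[(2S)-2-{[tert-butyl(diphenyl)silyl]oxymethyl}oxiran-2-yl]-6-oxoheptanal, via ozonide 7 (not isolated)
Conditions: O3, CH2Cl2, −78 °C; Me2S, −78 °C → rt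
Reagents that add atoms: ozone, [O-][O+]=O
Why: Ozonolysis with reductive work-up cleaves the only remaining alkene to the C1 aldehyde and the C5 methyl ketone. Epoxide and silyl ether are inert, and the neutral work-up keeps the epoxy ketone from ketalising.

Step 5
Reactants: 8 (3S)-3-[(2S)-2-{[tert-butyl(diphenyl)silyl]oxymethyl}oxiran-2-yl]-6-oxoheptanal
Product: 10 (3S,4S,5R)-5-{[tert-butyl(diphenyl)silyl]oxymethyl}-5-(hydroxymethyl)-4-(3-oxobutyl)oxolane-3-carbaldehyde, via hydroxy aldehyde 9 (not isolated)
Conditions: aq. CH2O, (R)-α,α-diphenylprolinol trimethylsilyl ether (20 mol%), pH 7 phosphate buffer, toluene, rt; PPTS (10 mol%), CH2Cl2, 0 °C → rt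
Reagents that add atoms: formaldehyde, C=O
Why: Enamine-mediated aldol addition of the aldehyde to formaldehyde, a far better electrophile than the C5 ketone, places C10 on C9. Mild acid then lets the new hydroxyl open the epoxide at its tertiary carbon (5-exo-tet, inversion at C11) faster than the ketone oxygen can (6-exo), closing the oxolane and freeing the C12 hydroxyl. C9 is set by the catalyst and, being α to the aldehyde, settles trans to the C8 chain in any case.

Step 6
Reactants: 10 (3S,4S,5R)-5-{[tert-butyl(diphenyl)silyl]oxymethyl}-5-(hydroxymethyl)-4-(3-oxobutyl)oxolane-3-carbaldehyde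
Product: 12 methyl (3S,4S,5R)-5-{[tert-butyl(diphenyl)silyl]oxymethyl}-5-(hydroxymethyl)-4-(3-oxobutyl)oxolane-3-carboxylate, via carboxylic acid 11 (not isolated)
Conditions: NaClO2, NaH2PO4, 2-methyl-2-butene, tBuOH/H2O, 0 °C → rt; Me3SiCHN2, MeOH/toluene, 0 °C
Reagents that add atoms: sodium chlorite, [Na+].[O-]Cl=O; trimethylsilyldiazomethane, C[Si](C)(C)C=[N+]=[N-]
Why: Pinnick oxidation is specific for the aldehyde and leaves the primary alcohol, ketone and silyl ether alone; the crude acid is methylated without base. The C12 hydroxyl is trans to C1 across the oxolane and cannot lactonise.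

Step 7
Reactants: 12 methyl (3S,4S,5R)-5-{[tert-butyl(diphenyl)silyl]oxymethyl}-5-(hydroxymethyl)-4-(3-oxobutyl)oxolane-3-carboxylate
Product: 13 oxolane-fused cycloheptane-1,3-dione (ketones at C1 and C5; C8 S; C9 S; C11 R; free C12 hydroxyl; C13 silyl ether)
Conditions: LiN(SiMe3)2 (3.3 equiv), THF, −78 → 0 °C; aq. HCl to pH 4
Reagents that add atoms: none
Why: Intramolecular Claisen (Dieckmann-type) condensation: the base deprotonates the ketone methyl group kinetically and the enolate acylates on the C1 ester, the resulting diketonate making the seven-membered closure irreversible. The usual competitor, closure from C6 to a 2-acetylcyclopentanone, would create a trans-fused bicyclo[3.3.0]octane and is disfavoured. The C12 hydroxyl is held as its alkoxide, to which the TBDPS group does not migrate at this temperature.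

Step 8
Reactants: 13 oxolane-fused cycloheptane-1,3-dione
Product: 14 C5 enol acetate and C12 acetate of 13 (3-acetoxycyclohept-2-en-1-one core with the ketone at C1; C8 S; C9 S; C11 R)
Conditions: Ac2O, pyridine, CH2Cl2, 0 °C → rt
Reagents that add atoms: acetic anhydride, CC(=O)OC(C)=O
Why: O-Acylation of the enolised dione goes to the less hindered oxygen on C5, since the C1 carbonyl is flanked by the ring-fusion carbon C9; this isomer is also the more stable one. The C12 hydroxyl is acetylated in the same operation, and omitting nucleophilic catalysts avoids C-acylation.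

Step 9
Reactants: 14 C5 enol acetate and C12 acetate of the dione; 15 acetylene
Product: 17 trans-fused cis-cyclonon-3-ene-1,5-dione (C8 S; C9 S; C11 R; free C12 hydroxyl; C13 silyl ether), via cyclobutene 16 (not isolated)
Conditions: C2H2 (sat.), hν (350 nm, Pyrex), CH2Cl2, −70 °C; K2CO3 (0.3 equiv), MeOH, 0 °C; pH 7 buffer
Reagents that add atoms: none
Why: The enone is the only chromophore absorbing at 350 nm; its triplet adds stepwise to acetylene through a 1,4-diradical that collapses to a cyclobutene, giving the bicyclo[5.2.0] adduct 16 with the acetoxy group on the fusion carbon C5. This is a de Mayo reaction, the known photocycloaddition of cyclic 1,3-dione enol acetates to alkenes and to acetylene followed by retro-aldol cleavage. The only ring closed is the four-membered one, by radical recombination; the nine-membered ring is not closed but results from opening the zero bridge. Methanolysis frees the C5 alkoxide, and retro-aldol cleavage of the C2–C5 bond, driven by cyclobutene strain with the C1 ketone as electron sink, makes C5 a ketone and C2 a methylene. No stereocentre is created that survives: C2 and C5 of 16 both become achiral, and C8, C9 and C11 are spectators. The alkene is cis because it was the cyclobutene double bond, and it lies next to C5 because the enol was fixed there in step 8. The long wavelength limits secondary photochemistry of the β,γ-unsaturated ketone 16, and cold, substoichiometric carbonate with a buffered quench is meant to avoid alkene migration towards C1, C9 epimerisation and transannular aldol. The C12 acetate is removed in the same methanolysis.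

Step 10
Reactants: 17 trans-fused cis-cyclonon-3-ene-1,5-dione
Product: 18 C1-methylidene cis-cyclononenone (ketone at C5; C8 S; C9 R; C11 R; free C12 hydroxyl; C13 silyl ether)
Conditions: Zn, CH2Br2, TiCl4, THF, 0 °C; then 17, CH2Cl2, 0 °C → rt
Reagents that add atoms: dibromomethane, BrCBr
Why: Takai–Lombardo methylenation: the reagent is not basic, so the acidic C2 and C9 positions are not enolised, and isolated ketones react ahead of enones with nucleophilic methylene donors, which directs it to C1. The free C12 hydroxyl only consumes extra reagent.

Step 11
Reactants: 18 C1-methylidene cis-cyclononenone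
Product: 19 (5S,8S,9R,11R)-C5 methyl carbinol (free C12 hydroxyl; C13 silyl ether)
Conditions: MeMgBr, CeCl3, THF, −78 °C
Reagents that add atoms: methylmagnesium bromide, C[Mg]Br
Why: MeCeCl2 is nucleophilic but barely basic, so it adds 1,2 to the enone carbonyl without conjugate addition or deprotonation at the doubly allylic C2. C5 is set by substrate control: the trans-fused oxolane and two ring alkenes restrict the nine-membered ring, and attack from its outer face is expected to give 5S. This assignment is the first thing to verify.

Step 12
Reactants: 19 (5S,8S,9R,11R)-C5 methyl carbinol; 20 stearoyl chloride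
Product: 21 C12 stearate of 19 (5S,8S,9R,11R; C13 silyl ether)
Conditions: pyridine, DMAP (cat.), CH2Cl2, 0 °C
Reagents that add atoms: none
Why: Acylation of the primary C12 hydroxyl; the tertiary allylic C5 hydroxyl is too hindered to react under these conditions.

Step 13
Reactants: 21 C12 stearate
Product: 22 C13 alcohol (5S,8S,9R,11S; C12 stearate)
Conditions: Bu4NF, AcOH, THF, rt
Reagents that add atoms: none
Why: Fluoride cleaves the silyl ether; buffering with acetic acid prevents 1,3-acyl migration from C12 to C13 and protects the tertiary allylic alcohol and the skipped diene.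

Step 14
Reactants: 22 C13 alcohol
Product: 23 C13 aldehyde (5S,8S,9R,11R; C12 stearate)
Conditions: Dess–Martin periodinane, NaHCO3, CH2Cl2, 0 °C → rt
Reagents that add atoms: none
Why: Dess–Martin oxidation of the only primary alcohol; the tertiary alcohol cannot be oxidised and the aldehyde has no α-hydrogen to epimerise.

Step 15
Reactants: 24 1-bromo-3-methylbut-2-ene; 25 1-phenyl-1H-tetrazole-5-thiol
Product: 26 5-[(3-methylbut-2-en-1-yl)sulfanyl]-1-phenyl-1H-tetrazole
Conditions: K2CO3, acetone, rt
Reagents that add atoms: none
Why: S-Alkylation of the thiolate with a primary allylic bromide (SN2).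

Step 16
Reactants: 26 5-[(3-methylbut-2-en-1-yl)sulfanyl]-1-phenyl-1H-tetrazole
Product: 27 5-[(3-methylbut-2-en-1-yl)sulfonyl]-1-phenyl-1H-tetrazole
Conditions: H2O2 (30% aq.), (NH4)6Mo7O24·4H2O (10 mol%), EtOH, 0 °C → rt
Reagents that add atoms: hydrogen peroxide, OO
Why: Molybdate-catalysed peroxide oxidation takes the sulfide to the sulfone and is chemoselective for sulfur over the trisubstituted alkene.

Step 17
Reactants: 23 C13 aldehyde; 27 5-[(3-methylbut-2-en-1-yl)sulfonyl]-1-phenyl-1H-tetrazole
Product: 28 target (5S,8S,9R,11R)
Conditions: KN(SiMe3)2, 1,2-dimethoxyethane, −60 °C → rt; aq. NH4Cl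
Reagents that add atoms: none
Why: Julia–Kocienski olefination: the metalated sulfone adds to the non-enolisable aldehyde, and Smiles rearrangement with loss of SO2 and the tetrazolyl oxide gives the C13=C14 alkene, expected mainly E for a hindered aldehyde under these conditions. Adding the base to the mixture of both partners at low temperature spares the stearate.

## Compound list

1 | (S)-(−)-limonene | CC(=C)[C@H]1CCC(C)=CC1 | starting material
2 | [2-[(1S)-4-methylcyclohex-3-en-1-yl]prop-2-en-1-yl]lithium | [Li]CC(=C)[C@H]1CCC(C)=CC1 | intermediate (not isolated)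
3 | dimethyl [2-[(1S)-4-methylcyclohex-3-en-1-yl]prop-2-en-1-yl]boronate | COB(OC)CC(=C)[C@H]1CCC(C)=CC1 | intermediate (not isolated)
4 | 2-[(1S)-4-methylcyclohex-3-en-1-yl]prop-2-en-1-ol | OCC(=C)[C@H]1CCC(C)=CC1 | intermediate
5 | [(2R)-2-[(1S)-4-methylcyclohex-3-en-1-yl]oxiran-2-yl]methanol | OC[C@@]2(CO2)[C@H]1CCC(C)=CC1 | intermediate
6 | tert-butyl{[(2S)-2-[(1S)-4-methylcyclohex-3-en-1-yl]oxiran-2-yl]methoxy}diphenylsilane | CC(C)(C)[Si](c3ccccc3)(c4ccccc4)OC[C@@]2(CO2)[C@H]1CCC(C)=CC1 | intermediate
7 | secondary ozonide of 6 (1,2,4-trioxolane across the former ring alkene, both acetal carbons as mixtures) | CC(C)(C)[Si](c3ccccc3)(c4ccccc4)OC[C@@]2(CO2)[C@H]1CCC5(C)OOC(O5)C1 | intermediate (not isolated)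
8 | (3S)-3-[(2S)-2-{[tert-butyl(diphenyl)silyl]oxymethyl}oxiran-2-yl]-6-oxoheptanal | CC(C)(C)[Si](c3ccccc3)(c4ccccc4)OC[C@@]2(CO2)[C@H](CC=O)CCC(C)=O | intermediate
9 | (2S,3S)-3-[(2S)-2-{[tert-butyl(diphenyl)silyl]oxymethyl}oxiran-2-yl]-2-(hydroxymethyl)-6-oxoheptanal | CC(C)(C)[Si](c3ccccc3)(c4ccccc4)OC[C@@]2(CO2)[C@H]([C@@H](CO)C=O)CCC(C)=O | intermediate (not isolated)
10 | (3S,4S,5R)-5-{[tert-butyl(diphenyl)silyl]oxymethyl}-5-(hydroxymethyl)-4-(3-oxobutyl)oxolane-3-carbaldehyde | CC(=O)CC[C@H]2[C@H](C=O)CO[C@@]2(CO[Si](c3ccccc3)(c4ccccc4)C(C)(C)C)CO | intermediate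
11 | (3S,4S,5R)-5-{[tert-butyl(diphenyl)silyl]oxymethyl}-5-(hydroxymethyl)-4-(3-oxobutyl)oxolane-3-carboxylic acid | CC(=O)CC[C@H]2[C@H](C(O)=O)CO[C@@]2(CO[Si](c3ccccc3)(c4ccccc4)C(C)(C)C)CO | intermediate (not isolated)
12 | methyl (3S,4S,5R)-5-{[tert-butyl(diphenyl)silyl]oxymethyl}-5-(hydroxymethyl)-4-(3-oxobutyl)oxolane-3-carboxylate | CC(=O)CC[C@H]2[C@H](C(=O)OC)CO[C@@]2(CO[Si](c3ccccc3)(c4ccccc4)C(C)(C)C)CO | intermediate
13 | trans-fused oxolane–cycloheptane-1,3-dione (C1 and C5 ketones; C8 S, C9 S, C11 R; C12 hydroxymethyl, C13 TBDPS ether) | O=C1CC(=O)CC[C@H]2[C@H]1CO[C@@]2(CO[Si](c3ccccc3)(c4ccccc4)C(C)(C)C)CO | intermediate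
14 | C5 enol acetate, C12 acetate of 13 (ketone at C1; C8 S, C9 S, C11 R) | O=C1C=C(OC(C)=O)CC[C@H]2[C@H]1CO[C@@]2(CO[Si](c3ccccc3)(c4ccccc4)C(C)(C)C)COC(C)=O | intermediate
15 | acetylene | C#C | starting material
16 | cyclobutene photoadduct (bicyclo[5.2.0]non-8-en-2-one core, acetoxy on C5, cis-fused at C2–C5, both facial isomers) | O=C1C5C=CC5(OC(C)=O)CC[C@H]2[C@H]1CO[C@@]2(CO[Si](c3ccccc3)(c4ccccc4)C(C)(C)C)COC(C)=O | intermediate (not isolated)
17 | trans-fused oxolane–(3Z)-cyclonon-3-ene-1,5-dione (C8 S, C9 S, C11 R; C12 hydroxymethyl, C13 TBDPS ether) | O=C1C/C=C\C(=O)CC[C@H]2[C@H]1CO[C@@]2(CO[Si](c3ccccc3)(c4ccccc4)C(C)(C)C)CO | intermediate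
18 | C1-methylidene (3Z)-cyclononen-5-one (C8 S, C9 R, C11 R; C12 hydroxymethyl, C13 TBDPS ether) | C=C1C/C=C\C(=O)CC[C@H]2[C@H]1CO[C@@]2(CO[Si](c3ccccc3)(c4ccccc4)C(C)(C)C)CO | intermediate
19 | (5S,8S,9R,11R)-C5 methyl carbinol (C12 hydroxymethyl, C13 TBDPS ether) | C=C1C/C=C\[C@@](C)(O)CC[C@H]2[C@H]1CO[C@@]2(CO[Si](c3ccccc3)(c4ccccc4)C(C)(C)C)CO | intermediate
20 | stearoyl chloride (octadecanoyl chloride) | ClC(=O)CCCCCCCCCCCCCCCCC | starting material
21 | (5S,8S,9R,11R)-C12 stearate, C13 TBDPS ether | C=C1C/C=C\[C@@](C)(O)CC[C@H]2[C@H]1CO[C@@]2(CO[Si](c3ccccc3)(c4ccccc4)C(C)(C)C)COC(=O)CCCCCCCCCCCCCCCCC | intermediate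
22 | (5S,8S,9R,11S)-C12 stearate, C13 alcohol | C=C1C/C=C\[C@@](C)(O)CC[C@H]2[C@H]1CO[C@@]2(CO)COC(=O)CCCCCCCCCCCCCCCCC | intermediate
23 | (5S,8S,9R,11R)-C12 stearate, C13 aldehyde | C=C1C/C=C\[C@@](C)(O)CC[C@H]2[C@H]1CO[C@@]2(C=O)COC(=O)CCCCCCCCCCCCCCCCC | intermediate
24 | 1-bromo-3-methylbut-2-ene | CC(C)=CCBr | starting material
25 | 1-phenyl-1H-tetrazole-5-thiol | Sc1nnnn1-c1ccccc1 | starting material
26 | 5-[(3-methylbut-2-en-1-yl)sulfanyl]-1-phenyl-1H-tetrazole | CC(C)=CCSc1nnnn1-c1ccccc1 | intermediate
27 | 5-[(3-methylbut-2-en-1-yl)sulfonyl]-1-phenyl-1H-tetrazole | CC(C)=CCS(=O)(=O)c1nnnn1-c1ccccc1 | intermediate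
28 | CNP0274030.1 (5S,8S,9R,11R) | C=C1C/C=C\[C@@](C)(O)CC[C@H]2[C@H]1CO[C@@]2(/C=C/C=C(C)C)COC(=O)CCCCCCCCCCCCCCCCC | target

## Step count and least certain steps

Total: 17 steps. Longest linear sequence: 15 steps (steps 1–14 and 17, from 1); steps 15 and 16 prepare sulfone 27.

**Step 9 (key step).**
- Most likely failure: the excited seven-membered enone relaxes by twisting about its C2=C5 bond faster than it is captured by acetylene, a gas of limited concentration and a modest triplet acceptor. Conversion then stalls, or dimerisation and secondary acyl-shift photochemistry of the β,γ-unsaturated ketone take over.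
- Second concern: during methanolysis, carbonate may move the alkene into conjugation with C1, epimerise C9 or start a transannular aldol. Low temperature, substoichiometric base and a buffered quench are the controls.
- Fallback: from 14, irradiate in the presence of a large excess of liquid (Z)-1,2-dichloroethene as acetylene surrogate to give the dichlorocyclobutane F1. Reductive 1,2-elimination with Bu3SnH and AIBN (benzene, 80 °C) then gives cyclobutene 16, which is taken through the same methanolysis to 17.

**Step 5.**
- Most likely failure: the C9 enamine adds to the C5 ketone instead of formaldehyde, the hydroxy aldehyde loses water to a 2-substituted acrolein, or in the acid stage the ketone oxygen opens the epoxide to a bicyclic ketal before the hydroxyl does.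
- Fallback: from 8, a Stork enamine alkylation (pyrrolidine, 4 Å MS; then BnOCH2Cl, MeCN; aqueous buffer) gives the α-(benzyloxymethyl) aldehyde F2, which cannot dehydrate. Hydrogenolysis (H2, Pd(OH)2 on carbon, EtOAc) releases 9, and the acid stage of step 5 with equilibration at C9 gives 10.

**Step 7.**
- Most likely failure: proton transfer to the C9 or C6 positions, or reversal of the Claisen addition, outruns the slow seven-membered closure, leading to C9 epimerisation and intermolecular condensation.
- Fallback: from acid 11 (isolated for this purpose), coupling with MeNHOMe·HCl (EDC, iPr2NEt, CH2Cl2) gives the N-methoxy-N-methylamide F3. Its acylation by the same kinetic enolate (LiN(SiMe3)2, THF, −78 °C) passes through a chelated adduct that cannot revert, and work-up gives 13.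

**Step 10.**
- Most likely failure: incomplete discrimination between the C1 ketone and the C5 enone, or Lewis acid-induced migration of the C3=C4 alkene.
- Fallback: from 17, selective ketalisation of the isolated C1 ketone (2-ethyl-2-methyl-1,3-dioxolane, TsOH cat.) gives the C1 dioxolane enone F4. MeMgBr/CeCl3 then gives the dioxolane carbinol F5, mild hydrolysis (PPTS, acetone/H2O) gives the keto carbinol F6, and methylenation of its single ketone (Zn, CH2Br2, TiCl4) gives 19.

**Step 11.**
- Most likely failure: poor facial selectivity at C5, because the preferred conformation of the nine-membered ring cannot be predicted with confidence.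
- Fallback: from 18, replace substrate control by reagent control with the Ti(OiPr)4-catalysed addition of Me2Zn in the presence of a chiral trans-cyclohexane-1,2-diyl bis(sulfonamide) diol ligand, its enantiomer chosen for 5S. This gives 19 directly and makes no new compound (F0).

**Step 17.**
- Most likely failure: erosion of E selectivity at C13=C14, because allylic sulfones are less selective than alkyl sulfones, leaving geometric isomers that are hard to separate from a lipophilic ester.
- Fallback: from 23, Takai iodo-olefination (CrCl2, CHI3, THF) gives the (E)-vinyl iodide F7. Suzuki coupling with 4,4,5,5-tetramethyl-2-(2-methylprop-1-en-1-yl)-1,3,2-dioxaborolane (Pd(PPh3)4, K3PO4, THF/H2O) then gives 28 with the geometry fixed.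

## Further compounds

F1 | step 9 | dichlorocyclobutane photoadduct of 14 (chlorines on C3 and C4, acetoxy on C5; stereoisomer mixture at C2–C5) | O=C1C5C(Cl)C(Cl)C5(OC(C)=O)CC[C@H]2[C@H]1CO[C@@]2(CO[Si](c3ccccc3)(c4ccccc4)C(C)(C)C)COC(C)=O
F2 | step 5 | (3S)-2-(benzyloxymethyl)-3-[(2S)-2-{[tert-butyl(diphenyl)silyl]oxymethyl}oxiran-2-yl]-6-oxoheptanal (C9 epimers) | CC(C)(C)[Si](c3ccccc3)(c4ccccc4)OC[C@@]2(CO2)[C@H](C(COCc5ccccc5)C=O)CCC(C)=O
F3 | step 7 | (3S,4S,5R)-5-{[tert-butyl(diphenyl)silyl]oxymethyl}-5-(hydroxymethyl)-N-methoxy-N-methyl-4-(3-oxobutyl)oxolane-3-carboxamide | CC(=O)CC[C@H]2[C@H](C(=O)N(C)OC)CO[C@@]2(CO[Si](c3ccccc3)(c4ccccc4)C(C)(C)C)CO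
F4 | step 10 | C1 ethylene ketal of 17 (C5 enone retained; C8 S, C9 S, C11 R) | C15(OCCO5)C/C=C\C(=O)CC[C@H]2[C@H]1CO[C@@]2(CO[Si](c3ccccc3)(c4ccccc4)C(C)(C)C)CO
F5 | step 10 | C1 ethylene ketal, (5S)-C5 methyl carbinol | C15(OCCO5)C/C=C\[C@@](C)(O)CC[C@H]2[C@H]1CO[C@@]2(CO[Si](c3ccccc3)(c4ccccc4)C(C)(C)C)CO
F6 | step 10 | C1 ketone, (5S)-C5 methyl carbinol | O=C1C/C=C\[C@@](C)(O)CC[C@H]2[C@H]1CO[C@@]2(CO[Si](c3ccccc3)(c4ccccc4)C(C)(C)C)CO
F0 | step 11 | none | none
F7 | step 17 | (5S,8S,9R,11S)-C12 stearate with (E)-2-iodoethenyl on C11 | C=C1C/C=C\[C@@](C)(O)CC[C@H]2[C@H]1CO[C@@]2(/C=C/I)COC(=O)CCCCCCCCCCCCCCCCC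
A1 | alternative 1 | trans-3,4-disubstituted oxolane with the C1 methylidene unit on C9, the C5 silyloxy vinyl chain on C8, and pivaloyloxymethyl and (trimethylsilyl)ethynyl groups on C11 | C=CCC(=C)[C@@H]1CO[C@@](C#C[Si](C)(C)C)(COC(=O)C(C)(C)C)[C@H]1CC[C@](C)(O[Si](CC)(CC)CC)C=C
A2 | alternative 2 | cyclononadiene carboxylic acid with C9 carboxyl, C8 3-(4-methoxybenzyloxy)prop-1-en-2-yl branch and C5 triethylsilyl ether | C=C1C/C=C\[C@@](C)(O[Si](CC)(CC)CC)CC[C@H](C(=C)COCc2ccc(OC)cc2)[C@H]1C(=O)O
A3 | alternative 3 | bis-silyl ether of the target diol (C5 triethylsilyl ether, C12 tert-butyldimethylsilyl ether) | C=C1C/C=C\[C@@](C)(O[Si](CC)(CC)CC)CC[C@H]2[C@H]1CO[C@@]2(/C=C/C=C(C)C)CO[Si](C)(C)C(C)(C)C
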